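**Plan**

Atoms carry labdane numbers: ring A is C1–C5 and C10, ring B is C5–C10, C17 is the acetoxymethyl carbon.
Retrosynthesis: C8–C17 is cut first (Stille coupling on the C7=C8 enol triflate of a C8 ketone), then C9–C11 (vinylogous aldol condensation with a C11–C15 aldehyde), then ring B across C6–C7 and C9–C10 into β-cyclocitral (ring A plus C6) and benzyl acetoacetate (C7–C8–C9 with a removable carboxyl on C7).
Forward: ring A is bought; ring B arises in one operation (condensation at C6/C7, then 6π-electrocyclisation joining C9 to C10); the side chain is joined at C9; one hydrogenation removes the carboxyl helper and saturates C5=C6 and C9=C11; C17 comes last.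
Enabling feature: the ring A double bond C5=C10 is conjugated with the C6 carbonyl, and C8 bears an oxygen between enolisable C9 and doubly activated C7, so after condensation the six ring B atoms form a hexatriene C10=C5–C6=C7–C8=C9 with C9 and C10 as termini.
Stereochemistry: C10 from a recoverable twofold-symmetric pyrrolidine bound at C8 during ring closure; C5 and C9 from hydrogen delivery anti to the C10 and axial C4 methyl groups; C13 from commercial (R)-3-methylglutaric acid monomethyl ester.

Key step: step 1

Remark: β-keto esters 7 and 11–13 are written as their chelated enol tautomers; the geometry of the C9=C11 bond in 13 is immaterial because it is hydrogenated.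

**Route**

Step 1
Reactants: 1 benzyl acetoacetate; 2 β-cyclocitral (2,6,6-trimethylcyclohex-1-ene-1-carbaldehyde); 3 trans-2,5-dimethylpyrrolidine of the handedness that delivers (4aS)-7
Product: 7 benzyl (4aS)-3-hydroxy-4a,8,8-trimethyl-4,4a,5,6,7,8-hexahydronaphthalene-2-carboxylate, via enamino ester 4 (not isolated), via aminotriene 5 (not isolated), via cyclised dienamine 6 (not isolated)
Conditions: 3 (1.1 equiv), toluene, 4 Å molecular sieves, 60 °C; then 2, CF3CO2H (10 mol %), 90 °C; then AcOH–NaOAc–H2O, THF, rt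
Reagents that add atoms: water (O)
Why: Proposed new method: the amine turns 1 into the tertiary enamino ester 4, whose C7 adds to the aldehyde of 2 and loses water, and tautomerisation of the resulting azoniatriene at the C9 methyl gives the push–pull 2-aminohexatriene 5 (C10=C5–C6=C7–C8(N)=C9), which should close by thermal 6π-electrocyclisation to 6 and is hydrolysed to 7. The closest known reaction type is the amine-mediated Knoevenagel condensation/6π-electrocyclisation (formal [3+3] annulation) of enals with enaminones and 1,3-dicarbonyl compounds, and the stereocontrol is modelled on the face-selective alkylation of enamines of trans-2,5-dialkylpyrrolidines; new is the transfer of that facial bias to the torquoselectivity of an all-carbon 6π closure. Ring B is the only ring closed, in a disrotatory 6π (6-endo) mode between the triene termini C9 and C10. The only new stereocentre, quaternary C10, is controlled by the auxiliary: the methyl group on the pyrrolidine carbon syn to C9 blocks one face of C9, so only one helical sense of the triene should close and this fixes which face of C10 bonds (C9 is a CH2 and C5 stays trigonal). The step needs site selectivity, secured because C7 is the only nucleophilic carbon of 4 and the tertiary nitrogen cannot cyclise. It is also stereoconvergent: the E/Z isomers of the C6=C7 bond and the dienamine tautomers of 5 interconvert through the iminium form and drain through the one irreversible closure.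

Step 2
Reactants: 8 (3R)-5-methoxy-3-methyl-5-oxopentanoic acid (methyl hydrogen (R)-3-methylglutarate)
Product: 9 methyl (3R)-5-hydroxy-3-methylpentanoate
Conditions: BH3·SMe2, THF, 0 °C → rt; MeOH quench; used crude without delay
Reagents that add atoms: none
Why: Borane reduces the carboxylic acid much faster than the methyl ester (chemoselective acid reduction) and leaves C13 untouched; prompt use avoids lactonisation of the δ-hydroxy ester.

Step 3
Reactants: 9 methyl (3R)-5-hydroxy-3-methylpentanoate
Product: 10 methyl (3R)-3-methyl-5-oxopentanoate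
Conditions: PhI(OAc)2, 2,2,6,6-tetramethylpiperidin-1-oxyl (10 mol %), CH2Cl2, rt
Reagents that add atoms: none
Why: The oxoammonium-mediated oxidation of a primary alcohol should stop at the aldehyde under neutral conditions that do not touch the ester or the β-stereocentre.

Step 4
Reactants: 7 benzyl (4aS)-3-hydroxy-4a,8,8-trimethyl-4,4a,5,6,7,8-hexahydronaphthalene-2-carboxylate; 10 methyl (3R)-3-methyl-5-oxopentanoate
Product: 13 benzyl (4aR)-3-hydroxy-4-[(3R)-5-methoxy-3-methyl-5-oxopentylidene]-4a,8,8-trimethyl-4,4a,5,6,7,8-hexahydronaphthalene-2-carboxylate, via aldol 11 (not isolated), via mesylate 12 (not isolated)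
Conditions: LiN(i-Pr)2 (2.2 equiv), THF, −78 → 0 °C; 10, −78 °C; AcOH quench; then MeSO2Cl, Et3N, CH2Cl2, 0 °C → rt
Reagents that add atoms: none
Why: γ-Deprotonation of the β-keto ester enolate gives a dianion that should react only at C9, its sole α'-position, in a vinylogous aldol addition to 10, and β-elimination of the mesylate through the ketone tautomer should give the C9=C11 alkylidene ketone without touching C10 or C13.

Step 5
Reactants: 13 benzyl (4aR)-3-hydroxy-4-[(3R)-5-methoxy-3-methyl-5-oxopentylidene]-4a,8,8-trimethyl-4,4a,5,6,7,8-hexahydronaphthalene-2-carboxylate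
Product: 15 methyl (3R)-3-methyl-5-[(1S,4aR,8aR)-5,5,8a-trimethyl-2-oxodecahydronaphthalen-1-yl]pentanoate, via keto acid 14 (not isolated)
Conditions: H2 (5 bar), Pd on carbon (10 wt %), EtOAc, rt → 40 °C
Reagents that add atoms: none
Why: Heterogeneous hydrogenation should saturate the exocyclic C9=C11 enone and the C5=C6 bond and hydrogenolyse the benzyl ester, the β-keto acid then losing CO2; hydrogen is delivered to C9 and C5 from the face opposite the axial C10 and C4 methyl groups, which sets the trans ring fusion and the equatorial side chain under kinetic control.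

Step 6
Reactants: 15 methyl (3R)-3-methyl-5-[(1S,4aR,8aR)-5,5,8a-trimethyl-2-oxodecahydronaphthalen-1-yl]pentanoate
Product: 16 methyl (3R)-3-methyl-5-[(1S,4aR,8aR)-5,5,8a-trimethyl-2-{[(trifluoromethyl)sulfonyl]oxy}-1,4,4a,5,6,7,8,8a-octahydronaphthalen-1-yl]pentanoate
Conditions: LiN(SiMe3)2 (1.05 equiv), THF, −78 °C; PhNTf2, −78 → 0 °C; H2O quench
Reagents that add atoms: N-phenylbis(trifluoromethanesulfonimide) (O=S(=O)(N(c1ccccc1)S(=O)(=O)C(F)(F)F)C(F)(F)F)
Why: Kinetic deprotonation by the hindered amide should occur at the C7 methylene and not at the C9 methine next to quaternary C10 or at the less acidic ester α-position, and O-triflation of the enolate (enol triflate formation) fixes the C7=C8 double bond without epimerising C9.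

Step 7
Reactants: 16 methyl (3R)-3-methyl-5-[(1S,4aR,8aR)-5,5,8a-trimethyl-2-{[(trifluoromethyl)sulfonyl]oxy}-1,4,4a,5,6,7,8,8a-octahydronaphthalen-1-yl]pentanoate
Product: 17 methyl (3R)-5-[(1S,4aR,8aR)-2-(hydroxymethyl)-5,5,8a-trimethyl-1,4,4a,5,6,7,8,8a-octahydronaphthalen-1-yl]-3-methylpentanoate
Conditions: Bu3SnCH2OH, Pd(PPh3)4 (5 mol %), LiCl (3 equiv), 1,4-dioxane, 100 °C
Reagents that add atoms: (tributylstannyl)methanol (CCCC[Sn](CCCC)(CCCC)CO)
Why: Stille coupling (oxidative addition of the vinyl triflate to zerovalent palladium, chloride-assisted transmetalation of the hydroxymethyl group from tin, reductive elimination) should install C17 on C8 with the double bond held at C7=C8.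

Step 8
Reactants: 17 methyl (3R)-5-[(1S,4aR,8aR)-2-(hydroxymethyl)-5,5,8a-trimethyl-1,4,4a,5,6,7,8,8a-octahydronaphthalen-1-yl]-3-methylpentanoate
Product: 18 methyl (3R)-5-[(1S,4aR,8aR)-2-(acetoxymethyl)-5,5,8a-trimethyl-1,4,4a,5,6,7,8,8a-octahydronaphthalen-1-yl]-3-methylpentanoate (CNP0149025.1)
Conditions: Ac2O, pyridine, 4-(dimethylamino)pyridine (5 mol %), CH2Cl2, rt
Reagents that add atoms: acetic anhydride (CC(=O)OC(C)=O)
Why: Nucleophile-catalysed acylation of the primary allylic alcohol should give the acetate without affecting any stereocentre or the methyl ester.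

**Compound list**

1 | benzyl acetoacetate (benzyl 3-oxobutanoate) | CC(=O)CC(=O)OCc1ccccc1 | starting material
2 | β-cyclocitral (2,6,6-trimethylcyclohex-1-ene-1-carbaldehyde) | CC1=C(C=O)C(C)(C)CCC1 | starting material
3 | trans-2,5-dimethylpyrrolidine (one enantiomer; the SMILES of 3–6 omit its stereocentres) | CC1CCC(C)N1 | starting material
4 | benzyl 3-(trans-2,5-dimethylpyrrolidin-1-yl)but-2-enoate | CC1CCC(C)N1C(C)=CC(=O)OCc1ccccc1 | intermediate
5 | benzyl 3-(trans-2,5-dimethylpyrrolidin-1-yl)-2-[(2,6,6-trimethylcyclohex-1-en-1-yl)methylidene]but-3-enoate | CC1CCC(C)N1C(=C)C(=CC1=C(C)CCCC1(C)C)C(=O)OCc1ccccc1 | intermediate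
6 | benzyl (4aS)-3-(trans-2,5-dimethylpyrrolidin-1-yl)-4a,8,8-trimethyl-4,4a,5,6,7,8-hexahydronaphthalene-2-carboxylate | C1C(N3C(C)CCC3C)=C(C(=O)OCc4ccccc4)C=C2C(C)(C)CCC[C@@]12C | intermediate
7 | benzyl (4aS)-3-hydroxy-4a,8,8-trimethyl-4,4a,5,6,7,8-hexahydronaphthalene-2-carboxylate | C1C(O)=C(C(=O)OCc3ccccc3)C=C2C(C)(C)CCC[C@@]12C | intermediate
8 | (3R)-5-methoxy-3-methyl-5-oxopentanoic acid | COC(=O)C[C@H](C)CC(=O)O | starting material
9 | methyl (3R)-5-hydroxy-3-methylpentanoate | COC(=O)C[C@H](C)CCO | intermediate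
10 | methyl (3R)-3-methyl-5-oxopentanoate | COC(=O)C[C@H](C)CC=O | intermediate
11 | benzyl (4aS)-3-hydroxy-4-[(3R)-1-hydroxy-5-methoxy-3-methyl-5-oxopentyl]-4a,8,8-trimethyl-4,4a,5,6,7,8-hexahydronaphthalene-2-carboxylate (epimers at C4 and the carbinol carbon) | COC(=O)C[C@H](C)CC(O)C1C(O)=C(C(=O)OCc3ccccc3)C=C2C(C)(C)CCC[C@@]12C | intermediate
12 | benzyl (4aS)-3-hydroxy-4-[(3R)-5-methoxy-3-methyl-1-(methylsulfonyloxy)-5-oxopentyl]-4a,8,8-trimethyl-4,4a,5,6,7,8-hexahydronaphthalene-2-carboxylate (epimers as in 11) | COC(=O)C[C@H](C)CC(OS(C)(=O)=O)C1C(O)=C(C(=O)OCc3ccccc3)C=C2C(C)(C)CCC[C@@]12C | intermediate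
13 | benzyl (4aR)-3-hydroxy-4-[(3R)-5-methoxy-3-methyl-5-oxopentylidene]-4a,8,8-trimethyl-4,4a,5,6,7,8-hexahydronaphthalene-2-carboxylate | COC(=O)C[C@H](C)CC=C1C(O)=C(C(=O)OCc3ccccc3)C=C2C(C)(C)CCC[C@@]12C | intermediate
14 | (4S,4aR,8aR)-4-[(3R)-5-methoxy-3-methyl-5-oxopentyl]-4a,8,8-trimethyl-3-oxodecahydronaphthalene-2-carboxylic acid (C2 epimers) | COC(=O)C[C@H](C)CC[C@@H]1C(=O)C(C(=O)O)C[C@@H]2C(C)(C)CCC[C@@]12C | intermediate
15 | methyl (3R)-3-methyl-5-[(1S,4aR,8aR)-5,5,8a-trimethyl-2-oxodecahydronaphthalen-1-yl]pentanoate | COC(=O)C[C@H](C)CC[C@@H]1C(=O)CC[C@@H]2C(C)(C)CCC[C@@]12C | intermediate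
16 | methyl (3R)-3-methyl-5-[(1S,4aR,8aR)-5,5,8a-trimethyl-2-{[(trifluoromethyl)sulfonyl]oxy}-1,4,4a,5,6,7,8,8a-octahydronaphthalen-1-yl]pentanoate | COC(=O)C[C@H](C)CC[C@@H]1C(OS(=O)(=O)C(F)(F)F)=CC[C@@H]2C(C)(C)CCC[C@@]12C | intermediate
17 | methyl (3R)-5-[(1S,4aR,8aR)-2-(hydroxymethyl)-5,5,8a-trimethyl-1,4,4a,5,6,7,8,8a-octahydronaphthalen-1-yl]-3-methylpentanoate | COC(=O)C[C@H](C)CC[C@@H]1C(CO)=CC[C@@H]2C(C)(C)CCC[C@@]12C | intermediate
18 | methyl (3R)-5-[(1S,4aR,8aR)-2-(acetoxymethyl)-5,5,8a-trimethyl-1,4,4a,5,6,7,8,8a-octahydronaphthalen-1-yl]-3-methylpentanoate | COC(=O)C[C@H](C)CC[C@@H]1C(COC(C)=O)=CC[C@@H]2C(C)(C)CCC[C@@]12C | target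

**Summary**

Total step count: 8.
Longest linear sequence: 7 steps (steps 2, 3, 4, 5, 6, 7, 8, from 8).

Steps most likely to fail:

1. Step 1 (proposed new method). The hindered enamino ester may condense slowly with the hindered aldehyde, the triene may fail to close at its fully substituted terminus, or the pyrrolidine may discriminate the two helical closures of 5 poorly. Fallback (cation–olefin bicyclisation and resolution instead of electrocyclisation, known reaction types only): from 1, γ-alkylation of the dianion (LiN(i-Pr)2, 2.1 equiv, THF, 0 °C) with geranyl bromide should give benzyl (6E)-7,11-dimethyl-3-oxododeca-6,10-dienoate F1. SnCl4 in CH2Cl2 at −78 → 0 °C should close rings A and B in one Lewis acid-promoted cation–olefin cyclisation terminated by the enol carbon, giving the racemic trans-fused bicyclic β-keto ester F2. This is resolved by preparative chromatography on a chiral stationary phase to the (1S,4aR,8aR) enantiomer F3. Alcohol 9 is converted (I2, PPh3, imidazole, CH2Cl2) into methyl (3S)-5-iodo-3-methylpentanoate F4, which has the same spatial arrangement as 9; the descriptor changes because iodine raises the priority of C4. F3 is C-alkylated at C9 with F4 (Cs2CO3, DMF) to the quaternary β-keto ester F5. Hydrogenolysis (H2, Pd on carbon, EtOAc) gives the β-keto acid F6, which loses CO2 and ketonises to the more stable C9 epimer. This returns to the route at 15 and replaces steps 1, 3, 4 and 5.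

2. Step 4. Proton transfer from the enolisable aldehyde to the dianion, lactonisation of the δ-hydroxy β-keto ester onto the benzyl ester, or sulfonylation of the enol oxygen may compete. Fallback (Lewis-acid instead of dianion chemistry): from 7, silylation (Me3SiCl, Et3N) gives the silyl enol ether F7, and LiN(i-Pr)2/Me3SiCl then gives the 1,3-bis(trimethylsilyloxy)diene F8. TiCl4-mediated vinylogous Mukaiyama aldol addition of F8 to 10 (CH2Cl2, −78 °C) should give aldol 11 after aqueous work-up; this returns to the route at 11, which is mesylated and eliminated to 13 as in step 4.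

3. Step 5. The reduction may stall at the hindered C5=C6 bond, or facial selectivity at C5 may erode on the catalyst surface. Fallback (radical hydrogen-atom transfer for the ring fusion): from 13, hydrogenation at 1 bar over Pd on carbon is stopped once the benzyl ester is cleaved, CO2 is lost and the exocyclic enone is saturated, giving the Δ5 ketone F9. The C5=C6 bond of F9 is then reduced with Mn(dpm)3 (dpm = dipivaloylmethanate), PhSiH3 and t-BuOOH in i-PrOH; in this hydrogen-atom-transfer hydrogenation the tertiary C5 radical should accept hydrogen to give the trans ring fusion, returning to the route at 15.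

Further compounds
F1 | step 1 | benzyl (6E)-7,11-dimethyl-3-oxododeca-6,10-dienoate | CC(C)=CCC/C(C)=C/CCC(=O)CC(=O)OCc1ccccc1
F2 | step 1 | benzyl 5,5,8a-trimethyl-2-oxodecahydronaphthalene-1-carboxylate (racemate of the trans-fused diastereomer with equatorial ester) | O=C(OCc1ccccc1)C1C(=O)CCC2C(C)(C)CCCC12C
F3 | step 1 | benzyl (1S,4aR,8aR)-5,5,8a-trimethyl-2-oxodecahydronaphthalene-1-carboxylate | O=C(OCc1ccccc1)[C@@H]1C(=O)CC[C@@H]2C(C)(C)CCC[C@@]12C
F4 | step 1 | methyl (3S)-5-iodo-3-methylpentanoate | COC(=O)C[C@H](C)CCI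
F5 | step 1 | benzyl (4aR,8aR)-1-[(3R)-5-methoxy-3-methyl-5-oxopentyl]-5,5,8a-trimethyl-2-oxodecahydronaphthalene-1-carboxylate (configuration at C1 immaterial) | COC(=O)C[C@H](C)CCC1(C(=O)OCc2ccccc2)C(=O)CC[C@@H]2C(C)(C)CCC[C@@]12C
F6 | step 1 | (4aR,8aR)-1-[(3R)-5-methoxy-3-methyl-5-oxopentyl]-5,5,8a-trimethyl-2-oxodecahydronaphthalene-1-carboxylic acid (configuration at C1 immaterial) | COC(=O)C[C@H](C)CCC1(C(=O)O)C(=O)CC[C@@H]2C(C)(C)CCC[C@@]12C
F7 | step 4 | benzyl (4aS)-4a,8,8-trimethyl-3-[(trimethylsilyl)oxy]-4,4a,5,6,7,8-hexahydronaphthalene-2-carboxylate | C1C(O[Si](C)(C)C)=C(C(=O)OCc3ccccc3)C=C2C(C)(C)CCC[C@@]12C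
F8 | step 4 | (4aS)-2-[(benzyloxy)(trimethylsilyloxy)methylidene]-4a,8,8-trimethyl-3-(trimethylsilyloxy)-2,4a,5,6,7,8-hexahydronaphthalene | C1=C(O[Si](C)(C)C)C(=C(O[Si](C)(C)C)OCc3ccccc3)C=C2C(C)(C)CCC[C@@]12C
F9 | step 5 | methyl (3R)-3-methyl-5-[(1S,8aS)-5,5,8a-trimethyl-2-oxo-1,2,3,5,6,7,8,8a-octahydronaphthalen-1-yl]pentanoate | COC(=O)C[C@H](C)CC[C@@H]1C(=O)CC=C2C(C)(C)CCC[C@@]12C
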